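From one charge you cannot tell a solid that dissolves in proportion to what lies there from one that dissolves at a steady pace per litre, and the earlier theta run has one charge.

| flask | solid substrate | reagent | remark | time |
|---|---|---|---|---|
| theta | 1 M | 2.4 M | run made earlier |  |
| flask | 2.0 M | 2.40 M |  | 12 min |

- theta (time / min: solid substrate / %, single product / %): 1.50: 93.6, 0.4; 3.00: 92.6, 0.4; 5.00: 87.0, 1.6; 6.00: 85.4, 2.2; 8.00: 82.3, 4.7; 10.0: 76.2, 6.7

(standard deviation of a reading: 1 percentage point)

- percent here means solid substrate units held: one idle adduct counts as two
- what is said of single product includes idle adduct
- solid substrate is a solid; its amount is given per volume of the solution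
- the numbers in the tables scatter by 1 percentage point (one standard deviation)
- candidate steps: reagent + bis adduct -> tris adduct; starting material + single product <-> idle adduct; solid substrate <-> starting material; starting material + reagent -> single product; single product -> over-reaction product; reagent + single product -> bis adduct; reagent + tris adduct -> tetra adduct
- at the start none of the solid substrate is in solution
- in an amount of single product, one idle adduct counts as one single product

* amount of solid substrate at 12 min, in percent of the solid substrate charged (only what is still solid)
* amount of single product at 12 min, in percent of the solid substrate charged
* amount of bis adduct at 12 min, in percent of the solid substrate charged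
* amount of tris adduct at 12 min, in percent of the solid substrate charged

Climb the ladder on the theta run. Between 1.50 min and 10.0 min its solid falls at 0.0205 M min⁻¹; call this r, the dissolving pace, the amount of solid leaving per litre of solution per minute. The first rung is the dissolved remainder, what is neither solid nor read as single product, 0.171 M at 10.0 min. Single product gains a rough 0.0100 M min⁻¹, so that pool turns over in about 17.1 min, longer than the asked 12 min. Next, the theta charge of solid divided by r gives 48.9 min, the flask's charge of solid divided by r gives 97.7 min, and the flask's reagent divided by r gives 117 min; each is longer than that turnover, and the last is the longest.

So freeze r. In the theta run it reads 0.0182 M min⁻¹ up to 6.00 min and 0.0230 M min⁻¹ after it, with no visible fall as the solid shrinks, though the scatter is wide. I commit to zero order in the solid: the theta loss carried to 12 min is 0.279 M, and over the flask's charge that leaves 86.1 % solid.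

The forecast, noting that “doubling the solid gives the same percentages if dissolution scales with solid”, gives 77 % solid, 8 % single product, 2 % bis adduct and 0.3 % tris adduct, so its solid stands 9.1 percentage points below mine.

The flask gives 86.1 % solid, 3.86 % single product, 0.908 % bis adduct and 0.0349 % tris adduct.

    reagent + bis adduct → tris adduct (k = 0.00580 M⁻¹ min⁻¹)
    starting material + single product ⇌ idle adduct, settled at all times (K = 0.930 M⁻¹)
    solid substrate ⇌ starting material, rate k3*(cs3 - [starting material]) while solid is left; crystals form when [starting material] > cs3 (solubility = 0.600 M, k = 0.0470 min⁻¹)
    starting material + reagent → single product (k = 0.0320 M⁻¹ min⁻¹)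
    single product → over-reaction product (k = 3.30 × 10⁻⁵ min⁻¹)
    reagent + single product → bis adduct (k = 0.0250 M⁻¹ min⁻¹)
    reagent + tris adduct → tetra adduct (k = 0.0330 M⁻¹ min⁻¹)

The dissolving step goes with the gap between starting material and its solubility, 0.60 M, and carries no amount of solid. This reckoning holds r fixed and has no reagent in it, so the neighbouring flask, charged with 0.96 M of reagent and otherwise like the flask, gets the same 86.1 % by it. That neighbour holds 86.6 % solid, and its single product is 2.07 %.

The data are simulated for substances that don't exist.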